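The data were generated by integration with made-up constants, and the scatter is random.

Take the rate at which Thursday's flask loses electrophile, and watch how that rate itself dies away.

in all of them: electrophile 10 mM
- Thursday's: nucleophile 12 mM; the very flask that is asked about, followed so far
- Monday's: nucleophile 18 mM; run made earlier
- flask: nucleophile 12.0 mM; time 4.0 min

| run | time / s | electrophile / % | target / % |
|---|---|---|---|
| Thursday's | 15.0 | 60.2 | 17.9 |
| Thursday's | 30.0 | 45.9 | 25.0 |
| Thursday's | 40.0 | 40.0 | 25.9 |
| Thursday's | 60.0 | 34.3 | 27.5 |
| Thursday's | 80.0 | 30.0 | 26.3 |
| Monday's | 20.0 | 44.5 | 27.4 |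
| Monday's | 40.0 | 30.8 | 29.1 |
| Monday's | 60.0 | 26.2 | 27.2 |
| Monday's | 80.0 | 23.4 | 25.1 |
| Monday's | 90.0 | 22.0 | 25.5 |

(each reading ± 0.5 percentage points)

- part of the electrophile that has reacted at 4.0 min
- share of the unused nucleophile that is free and not bound as protonated nucleophile, at 4.0 min

- percent here means electrophile units held: one idle adduct or homo dimer counts as two
- what is said of target includes idle adduct
- steps thought possible: nucleophile + target -> over-reaction product; nucleophile + acid set free <-> protonated nucleophile; electrophile + nucleophile -> acid set free + target; electrophile + target <-> idle adduct; 2 electrophile -> homo dimer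
- in an amount of target, one idle adduct counts as one target
- what has gone from electrophile into another species counts as reacted, even if it can come back
- the earlier runs do not show how much of nucleophile is bound; that part of a forecast is a guess

Over the first 15.0 s of Thursday's run, the electrophile goes at 1.59 min⁻¹ of its charge. Between 30.0 s and 40.0 s it goes at 0.354 min⁻¹, and between 60.0 s and 80.0 s at 0.129 min⁻¹. At the middle of that last window, 70.0 s, 32.1% stands. The last rate held to the asked time gives 36.5%, more than that, so the rate must fall further.

Between windows I read the time in which the rate falls by a factor e: first 18.3 s, then 34.7 s, about twice as long. I lengthen it by the same factor once more, to 65.7 s, the slowing time of the tail. A rate dying exponentially delivers rate times time constant, less the part that lies beyond the asked time, which from 70.0 s to 4.0 min makes 13.1%, so I expect 80.9% reacted. For fr I have no reckoning, since the runs do not show how much nucleophile is bound.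

The forecast says “Late on, its decay looks second order in electrophile” and gives 85% for c, above mine, and 25% for fr.

The flask gives 80.0% reacted and 6.68% free.

    nucleophile + target → over-reaction product (k = 4.20 M⁻¹ s⁻¹)
    nucleophile + acid set free ⇌ protonated nucleophile, settled at all times (K = 34000 M⁻¹)
    electrophile + nucleophile → acid set free + target (k = 1.90 M⁻¹ s⁻¹)
    electrophile + target ⇌ idle adduct, settled at all times (K = 280 M⁻¹)
    2 electrophile → homo dimer (k = 0.390 M⁻¹ s⁻¹)

At 4.00 min the flask holds 2.7% of its nucleophile charge free, beside 4.46 mM of protonated nucleophile. After 70.0 s the electrophile of this flask falls by 12.1%, against the 13.1% reckoned with my slowing time. Monday's run loses 0.0840 min⁻¹ between 60.0 s and 90.0 s, with 24.1% standing mid-window. With 65.7 s, the same reckoning gives 84.4% reacted at 4.0 min, and Monday's run then stands at 85.6%.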